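**Retrosynthetic overview** (iridoid numbering: C1 acylal, C3=C4 enol ether, C5/C9 ring fusion, C7 CHOH, C8 quaternary carbinol, C10 CH2OAc, C11 CH2O-isovaleryl)
1. The target comes from lipase-selective C11 isovalerylation of the desilylated acylal. The C1 acylal and C3=C4 enol ether come from a C1/C3 dialdehyde by acylative hemiacetalisation, so the dihydropyran ring is formed last.
2. The dialdehyde comes from a 1,5-diol, made by reducing a cis-fused δ-lactone. That lactone is the second ring, and it locks C5/C9 cis by epimerisation at C9.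
3. C8 (OH down, CH2OAc up) comes from a C8 exocyclic methylene, by hydroxyl-directed spiro-epoxidation and acetate opening. C7–O comes from α-hydroxylation of the cyclopentanone anti to the C5 side chain.
4. The cyclopentane (first ring, C5) comes from catalytic asymmetric Michael addition of malonate to cyclopentenone.

Assumption: the C4 epimers formed in Step 8 are carried as mixtures, because C4 becomes sp2 in Step 17. Silyl exchange between the two equivalent C3/C11 arms is harmless.

---

**Step 1**
Reactants: 1 cyclopent-2-en-1-one; 2 dimethyl malonate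
Product: 3 dimethyl 2-[(1S)-3-oxocyclopentyl]malonate
Conditions: La–Li–BINOL heterobimetallic catalyst (LLB, 10 mol %; BINOL enantiomer chosen to give the (S)-adduct), KOtBu (9 mol %), THF, 4 Å MS, rt
Reagents that add atoms: none
Why: Catalytic asymmetric Michael addition; the chiral Lewis acid/Brønsted base pair fixes the enone face and sets C5.

**Step 2**
Reactants: 3
Product: 4 methyl 2-[(1S)-3-oxocyclopentyl]acetate
Conditions: LiCl, H2O, DMSO, 150 °C
Reagents that add atoms: none
Why: Krapcho dealkoxycarbonylation removes one ester and leaves C5 untouched (it is β to the ketone and not enolisable).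

**Step 3**
Reactants: 4
Product: 5 methyl 2-[(1S,3S)-3-hydroxy-4-oxocyclopentyl]acetate (C7–OH trans to the side chain)
Conditions: LDA (1.05 equiv), THF, –78 °C; then Davis oxaziridine, –78 °C
Reagents that add atoms: 2-(phenylsulfonyl)-3-phenyloxaziridine, O=S(=O)(c1ccccc1)N1OC1c1ccccc1 (transfers O)
Why: Kinetic deprotonation at the remote α-carbon (C7) gives an enolate; electrophilic α-hydroxylation occurs anti to the C5 side chain (substrate control). The regioisomer is removed by chromatography.

**Step 4**
Reactants: 5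
Product: 6 methyl 2-[(1S,3S)-3-(TBS-oxy)-4-oxocyclopentyl]acetate
Conditions: TBSCl, imidazole, DMF, rt
Reagents that add atoms: TBSCl, CC(C)(C)[Si](C)(C)Cl
Why: Silylation protects the secondary alcohol and leaves all stereocentres unchanged.

**Step 5**
Reactants: 6
Product: 7 methyl 2-[4-(TBS-oxy)-2-(hydroxymethyl)-3-oxocyclopentyl]acetate (CH2OH trans to the side chain)
Conditions: LDA (1.05 equiv), THF, –78 °C; then monomeric CH2O, –78 → –40 °C; NH4Cl
Reagents that add atoms: formaldehyde, C=O (becomes C1)
Why: The unsubstituted α′-carbon (C9) is deprotonated, and aldol addition occurs anti to the C5 side chain. The C9 configuration is corrected in Step 6.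

**Step 6**
Reactants: 7
Product: 8 cis-fused δ-lactone ketone, 6-(TBS-oxy)hexahydrocyclopenta[c]pyran-3,7-dione
Conditions: DBU (20 mol %), toluene, 60 °C, 4 Å MS
Reagents that add atoms: none (MeOH is lost)
Why: C9 epimerises through the C8 enol, and only the cis epimer can close the six-membered lactone. This drains the equilibrium (Curtin–Hammett) and sets C5/C9 cis, while C7–O stays trans to both arms.

**Step 7**
Reactants: 8
Product: 9 7-methylene lactone, 6-(TBS-oxy)-7-methylenehexahydrocyclopenta[c]pyran-3-one
Conditions: Zn, CH2Br2, TiCl4, THF/CH2Cl2, 0 °C → rt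
Reagents that add atoms: dibromomethane, C(Br)Br (becomes C10)
Why: Takai–Lombardo methylenation is non-basic, so it does not epimerise C9 or C7 and leaves the lactone intact.

**Step 8**
Reactants: 9
Product: 10 4-(hydroxymethyl) lactone (C4 epimers)
Conditions: LDA (1.1 equiv), THF, –78 °C; then monomeric CH2O; NH4Cl at –78 °C
Reagents that add atoms: formaldehyde, C=O (becomes C11)
Why: Lactone enolate aldol with CH2O installs C11. C4 is destroyed later, so its configuration does not matter.

**Step 9**
Reactants: 10
Product: 11 4-[(TBS-oxy)methyl] lactone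
Conditions: TBSOTf, 2,6-lutidine, CH2Cl2, –78 °C
Reagents that add atoms: TBSOTf, CC(C)(C)[Si](C)(C)OS(=O)(=O)C(F)(F)F
Why: Low-temperature silylation avoids E1cB loss of the β-oxygen.

**Step 10**
Reactants: 11
Product: 12 diol (C1–OH and C3–OH free; methylene and both TBS groups intact)
Conditions: LiAlH4, THF, 0 °C
Reagents that add atoms: none (hydride adds H only)
Why: Lactone reduction to the 1,5-diol, with cis C1/C4 arms and all stereocentres retained.

**Step 11**
Reactants: 12
Product: 13 spiro-epoxy diol (epoxide O down, C10 up)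
Conditions: VO(acac)2 (5 mol %), TBHP, CH2Cl2, rt
Reagents that add atoms: tert-butyl hydroperoxide, CC(C)(C)OO (transfers O)
Why: Hydroxyl-directed epoxidation. The homoallylic C1–OH is on the lower face and delivers the vanadium peroxide syn to itself, while C7–OTBS blocks the upper face. This sets C8 (O down, C10 up).

**Step 12**
Reactants: 13
Product: 14 bis-PMB ether of 13
Conditions: NaH, PMBCl, TBAI, THF/DMF, 0 °C → rt
Reagents that add atoms: 4-methoxybenzyl chloride, COc1ccc(CCl)cc1
Why: Masks the primary alcohols so the tertiary carbinol can be silylated later. A trans-fused oxolane closure onto the epoxide is geometrically impossible.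

**Step 13**
Reactants: 14
Product: 15 C10-acetate, C8-tertiary alcohol
Conditions: CsOAc, AcOH (3 equiv), DMF, 80 °C
Reagents that add atoms: caesium acetate, CC(=O)[O-].[Cs+]; acetic acid, CC(=O)O
Why: Buffered SN2 attack of acetate at the unhindered primary epoxide carbon leaves the C8–O bond untouched, giving C8–OH down and C10H2OAc up.

**Step 14**
Reactants: 15
Product: 16 C8-OTES ether
Conditions: TESOTf, 2,6-lutidine, CH2Cl2, –78 → 0 °C
Reagents that add atoms: TESOTf, CC[Si](CC)(CC)OS(=O)(=O)C(F)(F)F
Why: Silylating the tertiary OH prevents retro-aldol or β-elimination in the later β-hydroxy aldehyde.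

**Step 15**
Reactants: 16
Product: 17 diol (PMB groups removed)
Conditions: DDQ, CH2Cl2/pH 7 buffer, 0 °C → rt
Reagents that add atoms: none
Why: Oxidative PMB cleavage; silyl ethers and the acetate are unaffected at neutral pH.

**Step 16**
Reactants: 17
Product: 18 C1/C3 dialdehyde
Conditions: Dess–Martin periodinane, NaHCO3, CH2Cl2, 0 °C → rt
Reagents that add atoms: none
Why: Buffered double oxidation of the two primary alcohols avoids amine bases that could epimerise C9 or eliminate.

**Step 17**
Reactants: 18
Product: 19 silylated acylal–enol ether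
Conditions: (iValCO)2O, Et3N, DMAP (cat.), CH2Cl2, 0 °C → rt
Reagents that add atoms: isovaleric anhydride, CC(C)CC(=O)OC(=O)CC(C)C
Why: The C3 aldehyde enolises and its enol oxygen adds to the C1 aldehyde (6-exo hemiacetalisation), and the hemiacetal oxygen is trapped as the isovalerate. Epimerisable C9 funnels to the cis-fused ring, and the 1β-acylal is favoured by the anomeric effect.

**Step 18**
Reactants: 19
Product: 20 desilylated acylal (C7-, C8- and C11-OH free)
Conditions: HF·pyridine, pyridine, THF, 0 °C → rt
Reagents that add atoms: none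
Why: Buffered fluoride removes the TBS and TES groups without acylal or enol-ether hydrolysis.

**Step 19**
Reactants: 20
Product: 21 target
Conditions: Novozym 435 (Candida antarctica lipase B, a serine hydrolase), vinyl isovalerate, MTBE, 25 °C
Reagents that add atoms: vinyl isovalerate, C=COC(=O)CC(C)C
Why: The lipase transesterifies only the unhindered primary allylic C11–OH, leaving the secondary C7–OH and tertiary C8–OH untouched.

---

**Compound list**
1 | cyclopent-2-en-1-one | O=C1C=CCC1 | starting material
2 | dimethyl malonate | COC(=O)CC(=O)OC | starting material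
3 | dimethyl 2-[(1S)-3-oxocyclopentyl]malonate | COC(=O)C(C(=O)OC)[C@H]1CCC(=O)C1 | intermediate
4 | methyl 2-[(1S)-3-oxocyclopentyl]acetate | COC(=O)C[C@H]1CCC(=O)C1 | intermediate
5 | methyl 2-[(1S,3S)-3-hydroxy-4-oxocyclopentyl]acetate | COC(=O)C[C@H]1C[C@H](O)C(=O)C1 | intermediate
6 | methyl 2-[(1S,3S)-3-(TBS-oxy)-4-oxocyclopentyl]acetate | COC(=O)C[C@H]1C[C@H](O[Si](C)(C)C(C)(C)C)C(=O)C1 | intermediate
7 | 2-(hydroxymethyl) ketone, CH2OH trans to side chain | COC(=O)C[C@H]1C[C@H](O[Si](C)(C)C(C)(C)C)C(=O)[C@@H]1CO | intermediate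
8 | cis-fused lactone ketone, 6-(TBS-oxy) | O=C1C[C@H]2C[C@H](O[Si](C)(C)C(C)(C)C)C(=O)[C@H]2CO1 | intermediate
9 | 7-methylene lactone | O=C1C[C@H]2C[C@H](O[Si](C)(C)C(C)(C)C)C(=C)[C@H]2CO1 | intermediate
10 | 4-(hydroxymethyl) lactone (C4 epimers) | O=C1C(CO)[C@H]2C[C@H](O[Si](C)(C)C(C)(C)C)C(=C)[C@H]2CO1 | intermediate
11 | 4-[(TBS-oxy)methyl] lactone | O=C1C(CO[Si](C)(C)C(C)(C)C)[C@H]2C[C@H](O[Si](C)(C)C(C)(C)C)C(=C)[C@H]2CO1 | intermediate
12 | diol (cyclopentane, exocyclic methylene) | OCC(CO[Si](C)(C)C(C)(C)C)[C@H]1C[C@H](O[Si](C)(C)C(C)(C)C)C(=C)[C@H]1CO | intermediate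
13 | spiro-epoxy diol | OCC(CO[Si](C)(C)C(C)(C)C)[C@H]1C[C@H](O[Si](C)(C)C(C)(C)C)[C@]2(CO2)[C@H]1CO | intermediate
14 | bis-PMB epoxide | COc1ccc(COCC(CO[Si](C)(C)C(C)(C)C)[C@H]2C[C@H](O[Si](C)(C)C(C)(C)C)[C@]3(CO3)[C@H]2COCc2ccc(OC)cc2)cc1 | intermediate
15 | C10-acetate, C8-OH, bis-PMB | COc1ccc(COCC(CO[Si](C)(C)C(C)(C)C)[C@H]2C[C@H](O[Si](C)(C)C(C)(C)C)[C@](O)(COC(C)=O)[C@H]2COCc2ccc(OC)cc2)cc1 | intermediate
16 | C8-OTES analogue of 15 | COc1ccc(COCC(CO[Si](C)(C)C(C)(C)C)[C@H]2C[C@H](O[Si](C)(C)C(C)(C)C)[C@](O[Si](CC)(CC)CC)(COC(C)=O)[C@H]2COCc2ccc(OC)cc2)cc1 | intermediate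
17 | diol after PMB removal | OCC(CO[Si](C)(C)C(C)(C)C)[C@H]1C[C@H](O[Si](C)(C)C(C)(C)C)[C@](O[Si](CC)(CC)CC)(COC(C)=O)[C@H]1CO | intermediate
18 | C1/C3 dialdehyde | O=CC(CO[Si](C)(C)C(C)(C)C)[C@H]1C[C@H](O[Si](C)(C)C(C)(C)C)[C@](O[Si](CC)(CC)CC)(COC(C)=O)[C@H]1C=O | intermediate
19 | silylated acylal–enol ether | CC(=O)OC[C@]1(O[Si](CC)(CC)CC)[C@H]2[C@H](OC(=O)CC(C)C)OC=C(CO[Si](C)(C)C(C)(C)C)[C@H]2C[C@@H]1O[Si](C)(C)C(C)(C)C | intermediate
20 | [(1S,4aS,6S,7R,7aS)-6,7-dihydroxy-1-(isovaleroyloxy)-4-(hydroxymethyl)-1,4a,5,6,7,7a-hexahydrocyclopenta[c]pyran-7-yl]methyl acetate | CC(=O)OC[C@]1(O)[C@H]2[C@H](OC(=O)CC(C)C)OC=C(CO)[C@H]2C[C@@H]1O | intermediate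
21 | [(1S,4aS,6S,7R,7aS)-6,7-dihydroxy-1-[(3-methylbutanoyl)oxy]-4-{[(3-methylbutanoyl)oxy]methyl}-1,4a,5,6,7,7a-hexahydrocyclopenta[c]pyran-7-yl]methyl acetate (CID42638123) | CC(=O)OC[C@]1(O)[C@H]2[C@H](OC(=O)CC(C)C)OC=C(COC(=O)CC(C)C)[C@H]2C[C@@H]1O | target

---

**Totals:** 19 steps; the longest linear sequence is 19 steps.

**Three steps most likely to fail**
1. **Step 11 (directed epoxidation face selectivity).** The homoallylic-OH direction may be weak or the C7–OTBS may not block the top face well. Fallback (different approach): omit the C7 oxygen (skip Steps 3–4). Convert the C8 ketone by Corey–Chaykovsky (convex-face CH2 delivery gives C10 up, O down) and isomerise the epoxide to the C7=C8 allylic alcohol. Then epoxidise from the convex face and hydrolyse with inversion at C8, so the trans-diol is set by ring shape.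
2. **Step 17 (acylative pyran closure).** The β-silyloxy aldehydes may eliminate or retro-aldolise. Fallback (different approach): use the malonate-type route, keeping C11 as CO2Me and forming the stable β-alkoxyacrylate lactol. Then reduce the ester with excess DIBAL on the lactol and bis-isovalerylate C1 and C11 in one step.
3. **Step 6 (cis-lock by epimerisation–lactonisation).** Retro-aldol or dehydration may compete with lactonisation. Fallback (different approach): Claisen-formylate ketone 6 at C9 and O-silylate to the hydroxymethylene enol ether. Hydrogenate from the face anti to the C5 side chain, which places CH2OTBS cis to it. Then desilylate and lactonise.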